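The cyclohexanone ring has a mirror plane through the carbinol carbon C1 and the carbonyl carbon C4, so its two CH2CH2 arms (C2–C3 and C6–C5) are identical. The ring is therefore cut at C3–C4 and C4–C5, with C4 excised as carbon monoxide. The precursor is an acyclic 3,3-disubstituted penta-1,4-diene that already carries the palmitate. In one flask, thexylborane ties the two vinyl groups into a temporary borinane, and carbon monoxide is then stitched in by two boron-to-carbon shifts, the second of which closes the six-membered carbocycle at C3–C4. Oxidation excises boron and unveils the ketone, delivering the target.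

Key step: step 3

Remark: the target is achiral (C1 and C4 lie on the mirror plane), so no stereocentre has to be set. ThxBH2 denotes thexylborane (2,3-dimethylbutan-2-ylborane), made in the flask from BH3·THF and 2,3-dimethylbut-2-ene.

Step 1
Reactants: 1 ethyl 3-hydroxypropanoate; 2 vinylmagnesium bromide
Product: 4 3-ethenylpent-4-ene-1,3-diol, via enone alkoxide 3 (not isolated)
Conditions: CH2=CHMgBr (3.3 equiv), THF, −40 to 0 °C; then sat. aq NH4Cl
Reagents that add atoms: vinylmagnesium bromide, C=C[Mg]Br
Why: Twofold Grignard addition to an ester: the first equivalent of 2 only deprotonates the hydroxyl (ethene is lost), the second adds to the ester to give enone 3 after loss of ethoxide, and 3, being more electrophilic than the ester, takes up the third equivalent by 1,2-addition at low temperature to give the tertiary bis-allylic alcohol, which has no stereocentre because its two vinyl groups are identical.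

Step 2
Reactants: 4 3-ethenylpent-4-ene-1,3-diol; 5 hexadecanoyl chloride; 6 1-(trimethylsilyl)imidazole
Product: 8 3-ethenyl-3-[(trimethylsilyl)oxy]pent-4-en-1-yl hexadecanoate, via hydroxy ester 7 (not isolated)
Conditions: 5 (1.0 equiv), pyridine, CH2Cl2, −10 to 0 °C; then 6 (1.5 equiv), rt; NaHCO3 work-up, Et3N-deactivated silica
Reagents that add atoms: hexadecanoyl chloride, CCCCCCCCCCCCCCCC(=O)Cl; 1-(trimethylsilyl)imidazole, C[Si](C)(C)n1ccnc1
Why: Chemoselective O-acylation followed by O-silylation: the acid chloride should esterify the unhindered primary hydroxyl much faster than the tertiary doubly allylic one, and the strong, non-acidic silyl donor 6 should then cap the tertiary hydroxyl in the same flask without ionising it, so that no B–H bond is lost to alcoholysis in step 3.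

Step 3
Reactants: 8 3-ethenyl-3-[(trimethylsilyl)oxy]pent-4-en-1-yl hexadecanoate; 9 carbon monoxide
Product: 14 2-(1-hydroxy-4-oxocyclohexyl)ethyl hexadecanoate, via thexylborinane 10 (not isolated), via acylborane 11 (not isolated), via boryl carbinol 12 (not isolated), via silyl ether ketone 13 (not isolated)
Conditions: ThxBH2 (1.0 equiv, from BH3·THF and 2,3-dimethylbut-2-ene), THF, 0 °C to rt, slow addition of 8 at high dilution; CO (70 atm), H2O (3 equiv), 50 °C; NaOAc, 30% H2O2, 30–40 °C; 1 M HCl, THF, rt
Reagents that add atoms: carbon monoxide, [C-]#[O+]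
Why: Thexylborane adds anti-Markovnikov to one vinyl group and the remaining B–H bond then adds across the second one within the same molecule (6-endo mode, boron to the terminal carbon), which closes the borinane 10, a temporary ring in which boron ties C3 to C5. Carbon monoxide binds to boron and a first 1,2-shift of a ring carbon from boron to carbon gives the seven-membered acylborane 11 (C4–C5 bond); water then induces the second 1,2-shift, which forms the C3–C4 bond and so closes the six-membered carbocycle by ring contraction of the boracycle to the boryl carbinol 12, the thexyl group being the poorest migrating group and staying on boron. Buffered H2O2 oxidises the two remaining B–C bonds, which excises boron and releases ketone 13, and dilute acid removes the trimethylsilyl group to give 14. The closest known reaction type is the cyclic hydroboration of 1,4-dienes with thexylborane followed by carbonylation–oxidation to cyclohexanones, a ketone synthesis that is known to tolerate ester groups. No stereocentre is formed because C1 and C4 lie on the mirror plane of the ring. The selectivity needed is terminal attack of boron, borinane over borolane or oligomer formation, and hydroboration in preference to ester reduction or B–H alcoholysis; it is secured by the quaternary C1 next to both alkenes (blocked internal positions and a Thorpe–Ingold effect), by slow addition at high dilution, by the silyl cap on the tertiary oxygen and by the low reactivity of thexylborane toward esters at 0 °C.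

Compound list
1 | ethyl 3-hydroxypropanoate | CCOC(=O)CCO | starting material
2 | vinylmagnesium bromide | C=C[Mg]Br | starting material
3 | 5-hydroxypent-1-en-3-one (present as its bromomagnesium alkoxide) | C=CC(=O)CCO | intermediate
4 | 3-ethenylpent-4-ene-1,3-diol | C=CC(O)(C=C)CCO | intermediate
5 | hexadecanoyl chloride (palmitoyl chloride) | CCCCCCCCCCCCCCCC(=O)Cl | starting material
6 | 1-(trimethylsilyl)imidazole | C[Si](C)(C)n1ccnc1 | starting material
7 | 3-ethenyl-3-hydroxypent-4-en-1-yl hexadecanoate | CCCCCCCCCCCCCCCC(=O)OCCC(O)(C=C)C=C | intermediate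
8 | 3-ethenyl-3-[(trimethylsilyl)oxy]pent-4-en-1-yl hexadecanoate | CCCCCCCCCCCCCCCC(=O)OCCC(O[Si](C)(C)C)(C=C)C=C | intermediate
9 | carbon monoxide | [C-]#[O+] | starting material
10 | 2-[1-(2,3-dimethylbutan-2-yl)-4-[(trimethylsilyl)oxy]borinan-4-yl]ethyl hexadecanoate | CCCCCCCCCCCCCCCC(=O)OCCC1(O[Si](C)(C)C)CCB(C(C)(C)C(C)C)CC1 | intermediate
11 | 2-[1-(2,3-dimethylbutan-2-yl)-2-oxo-5-[(trimethylsilyl)oxy]borepan-5-yl]ethyl hexadecanoate | CCCCCCCCCCCCCCCC(=O)OCCC1(O[Si](C)(C)C)CCB(C(C)(C)C(C)C)C(=O)CC1 | intermediate
12 | 2-[4-[(2,3-dimethylbutan-2-yl)(hydroxy)boranyl]-4-hydroxy-1-[(trimethylsilyl)oxy]cyclohexyl]ethyl hexadecanoate (either relative configuration, both converge) | CCCCCCCCCCCCCCCC(=O)OCCC1(O[Si](C)(C)C)CCC(O)(B(O)C(C)(C)C(C)C)CC1 | intermediate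
13 | 2-[4-oxo-1-[(trimethylsilyl)oxy]cyclohexyl]ethyl hexadecanoate | CCCCCCCCCCCCCCCC(=O)OCCC1(O[Si](C)(C)C)CCC(=O)CC1 | intermediate
14 | 2-(1-hydroxy-4-oxocyclohexyl)ethyl hexadecanoate | CCCCCCCCCCCCCCCC(=O)OCCC1(O)CCC(=O)CC1 | target

Total step count: 3. Longest linear sequence: 3 steps.

Steps most likely to fail

Step 3: the monoalkylthexylborane may hydroborate a second diene molecule instead of closing the borinane, or the second boron-to-carbon shift may stall, so that oxidation returns open-chain alcohols instead of the ketone. The fallback sets out from 8 and comes back at 14. Exhaustive hydroboration with 9-BBN and oxidation with NaBO3·4H2O should give 3-[2-(hexadecanoyloxy)ethyl]-3-[(trimethylsilyl)oxy]pentane-1,5-diol F1. MsCl and Et3N in CH2Cl2 should convert it into 3-[2-(hexadecanoyloxy)ethyl]-3-[(trimethylsilyl)oxy]pentane-1,5-diyl dimethanesulfonate F2. Double alkylation of tosylmethyl isocyanide (NaH, NaI cat., DMSO/Et2O; van Leusen ketone synthesis) should give 2-[4-isocyano-4-(4-methylbenzenesulfonyl)-1-[(trimethylsilyl)oxy]cyclohexyl]ethyl hexadecanoate F3, the second alkylation closing the same CH2–C bond of the ring. Dilute aqueous HCl in THF should then unmask the ketone and remove the silyl group to give 14.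

Step 1: conjugate addition of the Grignard reagent to enone 3, or ring closure of its alkoxide onto the enone, may erode the double 1,2-addition. The fallback sets out from 1 and comes back at 4. Silylation (TBSCl, imidazole, DMF) should give ethyl 3-[(tert-butyldimethylsilyl)oxy]propanoate F4. The vinylcerium reagent made from 2 and anhydrous CeCl3 (THF, −78 °C) should add twice in the 1,2-sense to give 1-[(tert-butyldimethylsilyl)oxy]-3-ethenylpent-4-en-3-ol F5. Bu4NF in THF should then release diol 4.

Step 2: silylation of the hindered tertiary hydroxyl may lag in the presence of the ester and pyridinium chloride, and forcing it risks ionisation of the doubly allylic carbinol. The fallback sets out from 4 and comes back at 8. Exhaustive silylation (TMSOTf, Et3N, CH2Cl2, −78 °C) should give 3-ethenyl-1,3-bis[(trimethylsilyl)oxy]pent-4-ene F6. Brief methanolysis (K2CO3 cat., MeOH, 0 °C) should free only the primary hydroxyl to give 3-ethenyl-3-[(trimethylsilyl)oxy]pent-4-en-1-ol F7. Steglich esterification with hexadecanoic acid (DCC, DMAP, CH2Cl2) should then give 8.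

Further compounds
F1 | step 3 | 3-[2-(hexadecanoyloxy)ethyl]-3-[(trimethylsilyl)oxy]pentane-1,5-diol | CCCCCCCCCCCCCCCC(=O)OCCC(O[Si](C)(C)C)(CCO)CCO
F2 | step 3 | 3-[2-(hexadecanoyloxy)ethyl]-3-[(trimethylsilyl)oxy]pentane-1,5-diyl dimethanesulfonate | CCCCCCCCCCCCCCCC(=O)OCCC(O[Si](C)(C)C)(CCOS(C)(=O)=O)CCOS(C)(=O)=O
F3 | step 3 | 2-[4-isocyano-4-(4-methylbenzenesulfonyl)-1-[(trimethylsilyl)oxy]cyclohexyl]ethyl hexadecanoate | CCCCCCCCCCCCCCCC(=O)OCCC1(O[Si](C)(C)C)CCC([N+]#[C-])(S(=O)(=O)c2ccc(C)cc2)CC1
F4 | step 1 | ethyl 3-[(tert-butyldimethylsilyl)oxy]propanoate | CCOC(=O)CCO[Si](C)(C)C(C)(C)C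
F5 | step 1 | 1-[(tert-butyldimethylsilyl)oxy]-3-ethenylpent-4-en-3-ol | C=CC(O)(C=C)CCO[Si](C)(C)C(C)(C)C
F6 | step 2 | 3-ethenyl-1,3-bis[(trimethylsilyl)oxy]pent-4-ene | C=CC(O[Si](C)(C)C)(C=C)CCO[Si](C)(C)C
F7 | step 2 | 3-ethenyl-3-[(trimethylsilyl)oxy]pent-4-en-1-ol | C=CC(O[Si](C)(C)C)(C=C)CCO
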